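**Plan**

1. Numbering: C7 is the guaiacyl CH2, C8 its ring carbon, C9 the OCH2 on C8; C8' is the other ring CH, C9' its OCH2, C7' the carbinol carbon. With C7' raised to the ketone, the oxolane (O, C9, C8, C8', C9') is a 3-aroyltetrahydrofuran whose two O-bound carbons are plain CH2 groups. That is the product pattern of a Prins–pinacol rearrangement of a formaldehyde acetal.
2. Retrosynthesis: C7'–OH goes back to C7'=O; C8–C9 and C8'–C9' are then cut together, giving an (R)-4-aryl-4-[(E)-alkenyl]-1,3-dioxolane. C8'=C8 is cut by cross-metathesis into eugenol triflate and a 4-aryl-4-vinyl-1,3-dioxolane. The dioxolane is cut at C9–O and C7'–O into formaldehyde and a vinylethylene carbonate made from acetosyringone.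
3. Forward order: the dioxolane is closed first (palladium-catalysed formaldehyde cycloaddition), the guaiacyl chain is joined by metathesis, and the key step turns the dioxolane into the oxolane, the only non-aromatic ring of the target. Ketone reduction and removal of both triflates finish the synthesis.
4. Stereochemistry: (R)-C7' comes from the chiral ligand in the palladium step. It is relayed to C8 (S) through the chair of the Prins step and is lost as C7' becomes the ketone. C8' (S, trans) follows from the suprafacial shift on the E-alkene and is also the stable α-keto epimer. (S)-C7' of the target comes from an oxazaborolidine reduction.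
5. Both phenols travel as aryl triflates, which should survive every step and do not bind the Lewis acid. They make the 3,5-dimethoxyaryl ring too electron-poor to ionise at the benzylic carbon, to migrate, or to trap the oxocarbenium ion.

Key step: step 8

Remark (assumption): the (Sa,S,S)-phosphoramidite is taken as the ligand antipode that delivers (R)-6; the sense is to be confirmed on 6, and the mirror-image ligand serves otherwise.

Remark (assumption): the Prins chair is taken to carry the aryl group of C7' equatorial and the tin-bound oxygen axial (normal for a geminal aryl/oxygen pair, with the axial stannate oxygen close to the oxocarbenium centre), so that (R)-9 gives (8S)-10.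

**Step 1**
Reactants: 1 acetosyringone
Product: 2 4-acetyl-2,6-dimethoxyphenyl trifluoromethanesulfonate (triflate)
Conditions: Tf2O (1.1 equiv), pyridine, CH2Cl2, 0 °C
Reagents that add atoms: trifluoromethanesulfonic anhydride, O=S(=O)(OS(=O)(=O)C(F)(F)F)C(F)(F)F
Why: O-sulfonylation (triflation) of the hindered phenol with pyridine as base leaves the ketone alone and installs the strongest electron-withdrawing phenol mask that should still tolerate the Grignard, palladium-allyl, ruthenium-carbene, Lewis-acid and borane steps ahead.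

**Step 2**
Reactants: 2 4-acetyl-2,6-dimethoxyphenyl triflate
Product: 3 4-(2-bromoacetyl)-2,6-dimethoxyphenyl triflate
Conditions: CuBr2 (2.1 equiv), EtOAc–CHCl3 (1:1), reflux
Reagents that add atoms: copper dibromide, [Cu+2].[Br-].[Br-]
Why: electrophilic α-bromination of the aryl methyl ketone through its enol with CuBr2 should stop at the monobromide and spare the ring, which is deactivated by the acyl and triflyloxy groups.

**Step 3**
Reactants: 3 4-(2-bromoacetyl)-2,6-dimethoxyphenyl triflate
Product: 4 rac-4-(1-bromo-2-hydroxybut-3-en-2-yl)-2,6-dimethoxyphenyl triflate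
Conditions: CH2=CHMgBr (1.15 equiv), THF, −78 °C; pH 7 buffer at −78 °C
Reagents that add atoms: vinylmagnesium bromide, C=C[Mg]Br
Why: Grignard 1,2-addition to the ketone is much faster at −78 °C than substitution at CH2Br, and an aryl triflate is inert to organomagnesium reagents in the absence of a transition-metal catalyst; the carbinol is made racemic on purpose because its configuration is reset in step 5.

**Step 4**
Reactants: 4 rac-4-(1-bromo-2-hydroxybut-3-en-2-yl)-2,6-dimethoxyphenyl triflate
Product: 5 rac-4-(4-ethenyl-2-oxo-1,3-dioxolan-4-yl)-2,6-dimethoxyphenyl triflate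
Conditions: CO2 (1 atm), Cs2CO3 (1.2 equiv), MeCN, 40 °C
Reagents that add atoms: carbon dioxide, O=C=O
Why: carboxylative cyclisation of a halohydrin, in which the cesium alkoxide takes up CO2 and the carbonate oxygen displaces the primary bromide (5-exo-tet SN2), is an established way to five-membered cyclic carbonates, and carbonate at 40 °C under CO2 is too mild to cleave the aryl triflate.

**Step 5**
Reactants: 5 rac-4-(4-ethenyl-2-oxo-1,3-dioxolan-4-yl)-2,6-dimethoxyphenyl triflate
Product: 6 4-[(4R)-4-ethenyl-1,3-dioxolan-4-yl]-2,6-dimethoxyphenyl triflate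
Conditions: Pd2(dba)3·CHCl3 (2.5 mol %), (Sa,S,S)-BINOL bis(1-phenylethyl)amine phosphoramidite (10 mol %), aq. CH2O (37 %, 3 equiv), THF, 40 °C
Reagents that add atoms: formaldehyde, C=O
Why: palladium-catalysed decarboxylative formal [3+2] cycloaddition of a vinylethylene carbonate with formaldehyde (Tsuji–Trost-type ionisation) passes through a zwitterionic π-allylpalladium alkoxide in which the old stereocentre is erased, the alkoxide adds to CH2O and the hemiacetal oxygen closes on the aryl-bearing allyl terminus under ligand control, which sets C7' as R in a dynamic kinetic asymmetric transformation, while the doubly ortho-flanked aryl triflate should not undergo oxidative addition to zerovalent palladium carrying a monodentate ligand at 40 °C.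

**Step 6**
Reactants: 7 eugenol (4-allyl-2-methoxyphenol)
Product: 8 4-allyl-2-methoxyphenyl triflate
Conditions: Tf2O (1.1 equiv), pyridine, CH2Cl2, 0 °C
Reagents that add atoms: trifluoromethanesulfonic anhydride, O=S(=O)(OS(=O)(=O)C(F)(F)F)C(F)(F)F
Why: O-triflation of the phenol as in step 1 gives the guaiacyl partner with the same electron-poor, Lewis-acid-silent phenol mask and an untouched allyl group.

**Step 7**
Reactants: 6 4-[(4R)-4-ethenyl-1,3-dioxolan-4-yl]-2,6-dimethoxyphenyl triflate; 8 4-allyl-2-methoxyphenyl triflate (3 equiv)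
Product: 9 4-{(4R)-4-[(1E)-3-(3-methoxy-4-triflyloxyphenyl)prop-1-en-1-yl]-1,3-dioxolan-4-yl}-2,6-dimethoxyphenyl triflate
Conditions: second-generation Hoveyda–Grubbs catalyst RuCl2(SIMes)(=CH–C6H4-2-OiPr) (5 mol %, two portions), 1,4-benzoquinone (10 mol %), CH2Cl2, 40 °C
Reagents that add atoms: none
Why: olefin cross-metathesis between a fast-reacting allylarene used in excess and a vinyl group on a fully substituted oxygenated carbon that cannot homodimerise should be selective, the bulky neighbour enforcing the E-alkene, benzoquinone suppressing migration of the allyl double bond, and the quaternary stereocentre staying untouched.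

**Step 8**
Reactants: 9 4-{(4R)-4-[(1E)-3-(3-methoxy-4-triflyloxyphenyl)prop-1-en-1-yl]-1,3-dioxolan-4-yl}-2,6-dimethoxyphenyl triflate
Product: 10 4-({(3S,4S)-4-[(3-methoxy-4-triflyloxyphenyl)methyl]oxolan-3-yl}carbonyl)-2,6-dimethoxyphenyl triflate (8S,8'S)
Conditions: SnCl4 (1.5 equiv), CH2Cl2, −78 → −20 °C; aq. NaHCO3
Reagents that add atoms: none
Why: SnCl4 opens the acetal at the bond between C9 and the oxygen on C7', leaving an O-methyleneoxonium ion on the primary oxygen; C8 of the alkene adds to C9, and the charge arriving at C8' is discharged by a 1,2-shift of C9' from C7' to C8', driven by the tin alkoxide, which becomes the aryl ketone. This is the Prins–pinacol rearrangement known for 4-alkenyl-1,3-dioxolanes. The cyclisation is a 6-endo-trig closure to an oxane through a chair, and the oxolane is what the ring-contracting shift leaves, so the target ring is closed by the new C8–C9 and C8'–C9' bonds. C8 becomes S by transfer from (R)-C7' through the chair that keeps the E-alkene substituent and the aryl group equatorial and the tin-bound oxygen axial; C8' becomes S because C9' arrives on the face on which C9 was bonded (syn addition to the E-alkene gives the trans ring), the arrangement that α-keto equilibration also favours. The step needs acetal opening and alkene attack to outrun heterolysis of the tertiary benzylic C–O bond, aryl migration and Friedel–Crafts capture of the oxocarbenium carbon by the ring position flanked by methoxy: the para-triflyloxy group makes the ring a poor cation stabiliser and a poor nucleophile, and the equatorial aryl group lies in the nodal plane of the C8' cation and cannot shift.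

**Step 9**
Reactants: 10 4-({(3S,4S)-4-[(3-methoxy-4-triflyloxyphenyl)methyl]oxolan-3-yl}carbonyl)-2,6-dimethoxyphenyl triflate
Product: 11 4-[(S)-hydroxy{(3S,4S)-4-[(3-methoxy-4-triflyloxyphenyl)methyl]oxolan-3-yl}methyl]-2,6-dimethoxyphenyl triflate
Conditions: 2-methyl-CBS-oxazaborolidine (0.3 equiv, in the antipode that leads to the 7'S carbinol), BH3·SMe2 (1.2 equiv), THF, −20 °C; MeOH
Reagents that add atoms: none
Why: Corey–Bakshi–Shibata reduction, in which the oxazaborolidine treats the aryl group as the large substituent and delivers hydride to the carbonyl face that gives the 7'S carbinol, is relied on to override the modest 1,2-induction from C8', and borane at −20 °C leaves the aryl triflates and the non-basic medium leaves C8' unepimerised.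

**Step 10**
Reactants: 11 4-[(S)-hydroxy{(3S,4S)-4-[(3-methoxy-4-triflyloxyphenyl)methyl]oxolan-3-yl}methyl]-2,6-dimethoxyphenyl triflate
Product: 12 4-[(S)-hydroxy{(3S,4S)-4-[(4-hydroxy-3-methoxyphenyl)methyl]oxolan-3-yl}methyl]-2,6-dimethoxyphenol (CNP0307127.2)
Conditions: Et4NOH (35 % aq., 6 equiv), 1,4-dioxane, rt; aq. NH4Cl to pH 7
Reagents that add atoms: none
Why: hydroxide attack at sulfur (S–O cleavage of aryl sulfonates) should free both phenols at room temperature without touching the oxolane, the methyl ethers or the three stereocentres, and the neutral work-up avoids acid-induced ionisation of the p-hydroxybenzylic alcohol.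

**Compound list**

1 | acetosyringone, 1-(4-hydroxy-3,5-dimethoxyphenyl)ethanone | CC(=O)c1cc(OC)c(O)c(OC)c1 | starting material
2 | 4-acetyl-2,6-dimethoxyphenyl triflate | CC(=O)c1cc(OC)c(OS(=O)(=O)C(F)(F)F)c(OC)c1 | intermediate
3 | 4-(2-bromoacetyl)-2,6-dimethoxyphenyl triflate | BrCC(=O)c1cc(OC)c(OS(=O)(=O)C(F)(F)F)c(OC)c1 | intermediate
4 | rac-4-(1-bromo-2-hydroxybut-3-en-2-yl)-2,6-dimethoxyphenyl triflate | OC(CBr)(C=C)c1cc(OC)c(OS(=O)(=O)C(F)(F)F)c(OC)c1 | intermediate
5 | rac-4-(4-ethenyl-2-oxo-1,3-dioxolan-4-yl)-2,6-dimethoxyphenyl triflate | O=C1OCC(C=C)(O1)c1cc(OC)c(OS(=O)(=O)C(F)(F)F)c(OC)c1 | intermediate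
6 | 4-[(4R)-4-ethenyl-1,3-dioxolan-4-yl]-2,6-dimethoxyphenyl triflate | C1OC[C@@](O1)(C=C)c1cc(OC)c(OS(=O)(=O)C(F)(F)F)c(OC)c1 | intermediate
7 | eugenol, 4-allyl-2-methoxyphenol | C=CCc1ccc(O)c(OC)c1 | starting material
8 | 4-allyl-2-methoxyphenyl triflate | C=CCc1ccc(OS(=O)(=O)C(F)(F)F)c(OC)c1 | intermediate
9 | 4-{(4R)-4-[(1E)-3-(3-methoxy-4-triflyloxyphenyl)prop-1-en-1-yl]-1,3-dioxolan-4-yl}-2,6-dimethoxyphenyl triflate | C1OC[C@@](O1)(/C=C/Cc2ccc(OS(=O)(=O)C(F)(F)F)c(OC)c2)c3cc(OC)c(OS(=O)(=O)C(F)(F)F)c(OC)c3 | intermediate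
10 | 4-({(3S,4S)-4-[(3-methoxy-4-triflyloxyphenyl)methyl]oxolan-3-yl}carbonyl)-2,6-dimethoxyphenyl triflate | COc1cc(C[C@@H]2COC[C@H]2C(=O)c3cc(OC)c(OS(=O)(=O)C(F)(F)F)c(OC)c3)ccc1OS(=O)(=O)C(F)(F)F | intermediate
11 | 4-[(S)-hydroxy{(3S,4S)-4-[(3-methoxy-4-triflyloxyphenyl)methyl]oxolan-3-yl}methyl]-2,6-dimethoxyphenyl triflate | COc1cc(C[C@@H]2COC[C@H]2[C@H](O)c3cc(OC)c(OS(=O)(=O)C(F)(F)F)c(OC)c3)ccc1OS(=O)(=O)C(F)(F)F | intermediate
12 | 4-[(S)-hydroxy{(3S,4S)-4-[(4-hydroxy-3-methoxyphenyl)methyl]oxolan-3-yl}methyl]-2,6-dimethoxyphenol | COc1cc(C[C@@H]2COC[C@H]2[C@H](O)c2cc(OC)c(O)c(OC)c2)ccc1O | target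

**Step count and risks**

Total: 10 steps. Longest linear sequence: 9 steps (steps 1–5 and 7–10, from 1 to 12).

The three steps most likely to fail:

Step 8. The cyclic formaldehyde acetal may open slowly, or mainly toward the tertiary oxygen. Heterolysis of the tertiary benzylic C–O bond (loss of the C7' configuration) or capture of the oxocarbenium carbon by the dimethoxyaryl ring could then overtake the Prins step. The fallback generates the same O-methyleneoxonium ion from an acyclic mixed acetal that can ionise only at the primary oxygen and needs a single equivalent of Lewis acid. It sets out from 5. Decarboxylative allylic substitution with water under zerovalent-palladium/phosphoramidite catalysis (Pd2(dba)3·CHCl3, Et3B co-catalyst, the ligand antipode that gives the R series) should give the tertiary vinylglycol 4-[(2R)-1,2-dihydroxybut-3-en-2-yl]-2,6-dimethoxyphenyl triflate F1. Cross-metathesis with 8 as in step 7, easier here because a free tertiary allylic alcohol is the more reactive olefin class, should give the E-diol 4-[(2R,3E)-1,2-dihydroxy-5-(3-methoxy-4-triflyloxyphenyl)pent-3-en-2-yl]-2,6-dimethoxyphenyl triflate F2. MEMCl and iPr2NEt should etherify only the primary hydroxyl to the (2-methoxyethoxy)methyl ether 4-[(2R,3E)-2-hydroxy-1-[(2-methoxyethoxy)methoxy]-5-(3-methoxy-4-triflyloxyphenyl)pent-3-en-2-yl]-2,6-dimethoxyphenyl triflate F3. SnCl4 (1.1 equiv, CH2Cl2, −78 °C), held by the two MEM oxygens, then expels 2-methoxyethoxide, and the free tertiary hydroxyl ends the Prins cyclisation by the same ring-contracting pinacol shift. The route is rejoined at 10.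

Step 7. Turnover at the vinyl group on the fully substituted carbon may be slow, so that self-metathesis and double-bond migration of the allylarene consume catalyst and partner. The fallback forms C8'=C8 by carbonyl olefination and sets out from 6. Ozonolysis (O3, CH2Cl2–MeOH, −78 °C; Me2S) should give the non-enolisable aldehyde 4-[(4R)-4-formyl-1,3-dioxolan-4-yl]-2,6-dimethoxyphenyl triflate F4. Commercial 2-(4-hydroxy-3-methoxyphenyl)ethanol is converted by Mitsunobu reaction with 1-phenyl-1H-tetrazole-5-thiol (PPh3, DIAD) into the sulfide 2-methoxy-4-{2-[(1-phenyl-1H-tetrazol-5-yl)sulfanyl]ethyl}phenol F5. Tf2O/pyridine then gives the aryl triflate 2-methoxy-4-{2-[(1-phenyl-1H-tetrazol-5-yl)sulfanyl]ethyl}phenyl triflate F6, and mCPBA gives the sulfone 2-methoxy-4-{2-[(1-phenyl-1H-tetrazol-5-yl)sulfonyl]ethyl}phenyl triflate F7. Julia–Kocienski olefination of F4 with F7 (KHMDS, DME, −60 °C) should give the E-alkene and rejoins the route at 9.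

Step 9. Facial selectivity may be poor, because the Felkin–Anh preference of the C8' stereocentre (C8 as the large group) points to the 7'R carbinol and opposes the catalyst. The fallback uses the substrate bias and then inverts; it sets out from 10. LiBH(s-Bu)3 (THF, −78 °C) should give the 7'R alcohol 4-[(R)-hydroxy{(3S,4S)-4-[(3-methoxy-4-triflyloxyphenyl)methyl]oxolan-3-yl}methyl]-2,6-dimethoxyphenyl triflate F8. Mitsunobu reaction with 4-nitrobenzoic acid (PPh3, DIAD, toluene, 0 °C) inverts C7' to the 7'S ester (S)-(3,5-dimethoxy-4-triflyloxyphenyl){(3S,4S)-4-[(3-methoxy-4-triflyloxyphenyl)methyl]oxolan-3-yl}methyl 4-nitrobenzoate F9. Et4NOH in dioxane–water then removes the benzoate together with both triflates and rejoins the route at 12.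

**Further compounds**

F1 | step 8 | 4-[(2R)-1,2-dihydroxybut-3-en-2-yl]-2,6-dimethoxyphenyl triflate | OC[C@@](O)(C=C)c1cc(OC)c(OS(=O)(=O)C(F)(F)F)c(OC)c1
F2 | step 8 | 4-[(2R,3E)-1,2-dihydroxy-5-(3-methoxy-4-triflyloxyphenyl)pent-3-en-2-yl]-2,6-dimethoxyphenyl triflate | OC[C@@](O)(/C=C/Cc2ccc(OS(=O)(=O)C(F)(F)F)c(OC)c2)c3cc(OC)c(OS(=O)(=O)C(F)(F)F)c(OC)c3
F3 | step 8 | 4-[(2R,3E)-2-hydroxy-1-[(2-methoxyethoxy)methoxy]-5-(3-methoxy-4-triflyloxyphenyl)pent-3-en-2-yl]-2,6-dimethoxyphenyl triflate | COCCOCOC[C@@](O)(/C=C/Cc2ccc(OS(=O)(=O)C(F)(F)F)c(OC)c2)c3cc(OC)c(OS(=O)(=O)C(F)(F)F)c(OC)c3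
F4 | step 7 | 4-[(4R)-4-formyl-1,3-dioxolan-4-yl]-2,6-dimethoxyphenyl triflate | C1OC[C@@](O1)(C=O)c1cc(OC)c(OS(=O)(=O)C(F)(F)F)c(OC)c1
F5 | step 7 | 2-methoxy-4-{2-[(1-phenyl-1H-tetrazol-5-yl)sulfanyl]ethyl}phenol | COc1cc(CCSc2nnnn2-c2ccccc2)ccc1O
F6 | step 7 | 2-methoxy-4-{2-[(1-phenyl-1H-tetrazol-5-yl)sulfanyl]ethyl}phenyl triflate | COc1cc(CCSc2nnnn2-c2ccccc2)ccc1OS(=O)(=O)C(F)(F)F
F7 | step 7 | 2-methoxy-4-{2-[(1-phenyl-1H-tetrazol-5-yl)sulfonyl]ethyl}phenyl triflate | COc1cc(CCS(=O)(=O)c2nnnn2-c2ccccc2)ccc1OS(=O)(=O)C(F)(F)F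
F8 | step 9 | 4-[(R)-hydroxy{(3S,4S)-4-[(3-methoxy-4-triflyloxyphenyl)methyl]oxolan-3-yl}methyl]-2,6-dimethoxyphenyl triflate | COc1cc(C[C@@H]2COC[C@H]2[C@@H](O)c3cc(OC)c(OS(=O)(=O)C(F)(F)F)c(OC)c3)ccc1OS(=O)(=O)C(F)(F)F
F9 | step 9 | (S)-(3,5-dimethoxy-4-triflyloxyphenyl){(3S,4S)-4-[(3-methoxy-4-triflyloxyphenyl)methyl]oxolan-3-yl}methyl 4-nitrobenzoate | COc1cc(C[C@@H]2COC[C@H]2[C@H](OC(=O)c3ccc(cc3)[N+](=O)[O-])c4cc(OC)c(OS(=O)(=O)C(F)(F)F)c(OC)c4)ccc1OS(=O)(=O)C(F)(F)F
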